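The route rests on cutting the γ-lactone ring (O–C6, C7, C11, C12) at C7–C11 and O–C6. In the target this ring has the E-C4=C5 alkene on its oxygen-bearing C6 and the oxygenated C8–C9 chain on C7. That is the signature of a malonyl radical attacking the C7 terminus of a C4=C5–C6=C7 diene, followed by carboxylate capture of the oxidised allyl unit at C6. One oxidative annulation thus builds the lactone, one C–C bond and the C6/C7 stereocentres from an open-chain E,E-diene bearing a C1 silyl ether and the C8/C9 dioxolane of D-glyceraldehyde. The ten-membered ring is closed later at C9–C10.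

Key step: step 4

Remark: locants are the germacrane numbers of the target (ring C1–C10, lactone C11–C13 with its oxygen on C6, ester carbon C14 on C10, methyl C15 on C4); the C1 silyl group of the diene is TBDPS instead of TBS so that it survives acetic acid; the ring closure of step 17 is assumed to give mainly the 8,9-anti alcohol, which is immaterial because step 18 erases C9; the SMILES define every configuration.

Step 1
Reactants: 1 pent-4-yn-1-ol
Product: 2 tert-butyl(pent-4-yn-1-yloxy)diphenylsilane
Conditions: TBDPSCl, imidazole, CH2Cl2, 0 °C to rt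
Reagents that add atoms: tert-butyl(chloro)diphenylsilane, CC(C)(C)[Si](Cl)(c1ccccc1)c1ccccc1
Why: Imidazole-promoted silylation of a primary alcohol; the TBDPS ether is chosen because it tolerates the acetic acid medium of step 4.

Step 2
Reactants: 3 (R)-glyceraldehyde acetonide
Product: 4 (4S)-4-[(E)-2-iodoethenyl]-2,2-dimethyl-1,3-dioxolane
Conditions: CrCl2, CHI3, THF/dioxane, 0 °C to rt
Reagents that add atoms: iodoform, IC(I)I
Why: Takai iodo-olefination with divalent chromium converts aldehydes into E-alkenyl iodides under neutral conditions, so the α-alkoxy centre C8 should not epimerise.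

Step 3
Reactants: 2 tert-butyl(pent-4-yn-1-yloxy)diphenylsilane; 4 (4S)-4-[(E)-2-iodoethenyl]-2,2-dimethyl-1,3-dioxolane
Product: 6 E,E-diene (TBDPS ether), via alkenylalane 5 (not isolated)
Conditions: AlMe3, Cp2ZrCl2 (cat.), CH2Cl2, 0 °C to rt; volatiles removed; then 4, ZnCl2 (co-catalyst), Pd(PPh3)4 (cat.), THF, rt
Reagents that add atoms: trimethylaluminium, C[Al](C)C
Why: Negishi zirconium-catalysed syn-carboalumination puts the methyl on C4 and aluminium on C5 with E geometry, and the palladium-catalysed Negishi coupling with the E-iodide forms C5–C6 with retention at both alkenes.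

Step 4
Reactants: 6 E,E-diene (TBDPS ether); 7 methyl hydrogen malonate
Product: 8 trans α-carbomethoxy γ-lactone with the E-alkenyl arm on C6 and the dioxolane on C7
Conditions: Mn(OAc)3 (2.2 equiv), Cu(OAc)2 (0.2 equiv), KOAc, AcOH, 35 °C
Reagents that add atoms: none
Why: Trivalent manganese enolises and oxidises the malonic half-ester to an electrophilic malonyl radical that adds to C7, the less substituted diene terminus, giving the C6–C5–C4 allyl radical; divalent copper oxidises it to the allyl cation (or an allylcopper species) and the free carboxyl closes on C6. This is the known Mn(OAc)3 oxidative lactone annulation of alkenes and 1,3-dienes with malonic acid derivatives. The ring (O, C12, C11, C7, C6) closes by 5-exo attack of oxygen on the allyl terminus C6 in preference to seven-membered closure at C4, and the C4=C5 bond stays E. C7 is set by radical attack on the alkene face anti to the C8–O bond of the dioxolane (C8–H in the alkene plane), which gives the 7,8-anti relation of the target; C6 is set in the ring closure, trans to the C7 substituent, and the epimerisable C11 settles trans. Attack at C7 and not C4 relies on the hindered trisubstituted C4 end, chemoselectivity on the diene being the only oxidisable π system, and survival of the ketal on the KOAc buffer and low temperature; the face selectivity at C7 is the least secure element.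

Step 5
Reactants: 8 trans α-carbomethoxy γ-lactone (C1 TBDPS ether)
Product: 9 C1 primary alcohol
Conditions: HF·pyridine, pyridine, THF, 0 °C to rt
Reagents that add atoms: none
Why: Fluoride-mediated desilylation with buffered HF·pyridine leaves the ketal, the lactone and the acidic C11–H untouched.

Step 6
Reactants: 9 C1 primary alcohol
Product: 10 C1 aldehyde
Conditions: TEMPO (cat.), PhI(OAc)2, CH2Cl2, rt
Reagents that add atoms: none
Why: TEMPO/PhI(OAc)2 oxidation stops at the aldehyde and, being neither basic nor strongly electrophilic, spares the malonate-type C–H and the trisubstituted alkene.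

Step 7
Reactants: 10 C1 aldehyde
Product: 11 terminal alkyne (C1≡C10–H)
Conditions: dimethyl (1-diazo-2-oxopropyl)phosphonate, K2CO3, MeOH, 0 °C to rt; NH4Cl work-up
Reagents that add atoms: dimethyl (1-diazo-2-oxopropyl)phosphonate, COP(=O)(OC)C(=[N+]=[N-])C(C)=O
Why: Ohira–Bestmann (Seyferth–Gilbert) homologation adds C10; it is placed before the α-methylene lactone exists because methanolic carbonate would add to that acceptor, whereas the α-carbomethoxy lactone is only deprotonated and returns on work-up.

Step 8
Reactants: 11 terminal alkyne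
Product: 12 α-carboxy lactone
Conditions: LiOH, THF/H2O, 0 °C; work-up at pH 3 (aq. HCl, 0 °C)
Reagents that add atoms: lithium hydroxide, [Li+].[OH-]
Why: Saponification of the activated malonate-type methyl ester; any lactone opened by hydroxide recloses on acidification, so both paths converge on 12.

Step 9
Reactants: 12 α-carboxy lactone
Product: 14 α-methylene lactone alkyne, via Mannich base 13 (not isolated)
Conditions: (CH2O)n, Et2NH, THF, 65 °C
Reagents that add atoms: formaldehyde (as paraformaldehyde), C=O; diethylamine, CCNCC (its atoms stay in 13 only)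
Why: Decarboxylative Mannich methylenation of a malonic half-acid forms C11=C13 with loss of CO2 and amine, the classical entry to α-methylene γ-lactones; C11 ceases to be a stereocentre.

Step 10
Reactants: 14 α-methylene lactone alkyne
Product: 15 1-iodoalkyne
Conditions: NIS, AgNO3 (cat.), acetone, rt, dark
Reagents that add atoms: N-iodosuccinimide, O=C1CCC(=O)N1I
Why: Silver-catalysed iodination of a terminal alkyne is neutral and leaves the Michael acceptor and the ketal alone.

Step 11
Reactants: 15 1-iodoalkyne
Product: 16 8,9-diol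
Conditions: AcOH/THF/H2O (3:1:1), 45 °C
Reagents that add atoms: none
Why: Acid hydrolysis of the terminal isopropylidene ketal, under which lactone, iodoalkyne and alkenes are stable and translactonisation is slow.

Step 12
Reactants: 16 8,9-diol
Product: 17 C9 triethylsilyl ether
Conditions: Et3SiCl, imidazole, CH2Cl2, −40 to −20 °C
Reagents that add atoms: chlorotriethylsilane, CC[Si](Cl)(CC)CC
Why: Selective silylation of the primary C9 hydroxyl over the hindered secondary C8 hydroxyl at low temperature.

Step 13
Reactants: 18 methyl 2-(hydroxymethyl)acrylate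
Product: 19 methyl 2-[(tert-butyldimethylsilyloxy)methyl]acrylate
Conditions: TBSCl, imidazole, CH2Cl2, 0 °C to rt
Reagents that add atoms: tert-butyl(chloro)dimethylsilane, CC(C)(C)[Si](C)(C)Cl
Why: Standard silylation of a primary allylic alcohol.

Step 14
Reactants: 19 methyl 2-[(tert-butyldimethylsilyloxy)methyl]acrylate
Product: 20 2-[(tert-butyldimethylsilyloxy)methyl]acrylic acid
Conditions: LiOH, THF/H2O, 0 °C; work-up at pH 4 (aq. HCl)
Reagents that add atoms: lithium hydroxide, [Li+].[OH-]
Why: Ester saponification; at 0 °C hydroxide attacks the ester carbonyl faster than it adds to the α-substituted acrylate.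

Step 15
Reactants: 17 C9 triethylsilyl ether; 20 2-[(tert-butyldimethylsilyloxy)methyl]acrylic acid
Product: 22 C8 acrylate ester, via mixed anhydride 21 (not isolated)
Conditions: 20, 2,4,6-trichlorobenzoyl chloride, Et3N, toluene, rt; then 17, DMAP, 0 °C to rt
Reagents that add atoms: 2,4,6-trichlorobenzoyl chloride, O=C(Cl)c1c(Cl)cc(Cl)cc1Cl (its atoms stay in 21 only)
Why: Yamaguchi esterification acylates the hindered secondary C8 hydroxyl through the mixed anhydride without touching a stereocentre.

Step 16
Reactants: 22 C8 acrylate ester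
Product: 23 C9 aldehyde
Conditions: (COCl)2, DMSO, CH2Cl2, −78 to −40 °C; then i-Pr2NEt, −78 to −20 °C
Reagents that add atoms: none
Why: Swern conditions are known to desilylate and oxidise primary triethylsilyl ethers directly while sparing TBS ethers, so no free primary alcohol appears next to the C8 ester and acyl migration is avoided.

Step 17
Reactants: 23 C9 aldehyde
Product: 24 ten-membered cyclic propargylic alcohol (8,9-anti, 9R)
Conditions: CrCl2 (8 equiv), THF, rt, syringe-pump addition of 23 (final 0.003 M)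
Reagents that add atoms: none
Why: Nozaki–Hiyama–Kishi-type addition of the alkynylchromium species from a 1-iodoalkyne to an aldehyde is an established medium-ring closure that tolerates esters, lactones and acrylates; addition anti to the C8–O bond (Cornforth/Felkin) should favour the 8,9-anti alcohol.

Step 18
Reactants: 24 cyclic propargylic alcohol
Product: 25 cyclic ynone
Conditions: Dess–Martin periodinane, pyridine, CH2Cl2, 0 °C
Reagents that add atoms: none
Why: Dess–Martin oxidation of a propargylic alcohol under buffered, non-basic conditions that should not enolise C8.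

Step 19
Reactants: 25 cyclic ynone
Product: 26 cyclic propargylic alcohol (8,9-syn, 9S)
Conditions: (R)-2-methyl-CBS-oxazaborolidine, catecholborane, toluene/CH2Cl2, −78 °C
Reagents that add atoms: none
Why: Corey–Bakshi–Shibata reduction with the alkyne as the small group; the (R)-oxazaborolidine should deliver hydride to give the 9S carbinol, the same sense as Felkin-type hydride attack anti to the C8–O bond, and catecholborane at −78 °C spares esters and alkenes.

Step 20
Reactants: 26 cyclic propargylic alcohol (9S)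
Product: 28 alkenyl iodide, via alkenylstannane 27 (not isolated)
Conditions: Bu3SnH, PdCl2(PPh3)2 (cat.), THF, 0 °C; then NIS, 0 °C
Reagents that add atoms: N-iodosuccinimide, O=C1CCC(=O)N1I; tributyltin hydride, CCCC[SnH](CCCC)CCCC (tin stays in 27 only)
Why: Palladium-catalysed syn-hydrostannation of a propargylic alcohol places tin on the carbon next to the carbinol (C10) and hydrogen on C1, which in the ring gives the cis-cycloalkene, and iododestannylation proceeds with retention.

Step 21
Reactants: 28 alkenyl iodide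
Product: 29 methyl enoate with free C9 hydroxyl
Conditions: Pd(PPh3)4 (cat.), CO (3 atm), MeOH, i-Pr2NEt, DMF, 40 °C
Reagents that add atoms: carbon monoxide, [C-]#[O+]; methanol, CO
Why: Palladium-catalysed methoxycarbonylation of an alkenyl iodide (oxidative addition to zerovalent palladium, CO insertion, methanolysis) retains the alkene geometry, and the CO pressure lets insertion outrun a transannular Heck reaction.

Step 22
Reactants: 29 methyl enoate with free C9 hydroxyl
Product: 30 C9 acetate (side-chain TBS ether of the target)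
Conditions: Ac2O, pyridine, DMAP (cat.), CH2Cl2, 0 °C
Reagents that add atoms: acetic anhydride, CC(=O)OC(C)=O
Why: DMAP-catalysed acetylation of a secondary allylic alcohol, fast enough at 0 °C to precede any acyl migration from O8.

Step 23
Reactants: 30 C9 acetate (side-chain TBS ether)
Product: 31 CNP0291058.1
Conditions: HF·pyridine, pyridine, THF, 0 °C
Reagents that add atoms: none
Why: Buffered fluoride desilylation frees the primary allylic alcohol without touching the acetate, the esters or the two Michael acceptors.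

Compound list
1 | pent-4-yn-1-ol | C#CCCCO | starting material
2 | tert-butyl(pent-4-yn-1-yloxy)diphenylsilane | C#CCCCO[Si](c1ccccc1)(c1ccccc1)C(C)(C)C | intermediate
3 | (R)-glyceraldehyde acetonide, (4R)-2,2-dimethyl-1,3-dioxolane-4-carbaldehyde | CC1(C)OC[C@@H](O1)C=O | starting material
4 | (4S)-4-[(E)-2-iodoethenyl]-2,2-dimethyl-1,3-dioxolane | CC1(C)OC[C@@H](O1)/C=C/I | intermediate
5 | dimethyl[(1E)-2-methyl-5-(TBDPS-oxy)pent-1-en-1-yl]aluminium (Al cis to the new methyl) | C[Al](C)/C=C(\C)CCCO[Si](c1ccccc1)(c1ccccc1)C(C)(C)C | intermediate (not isolated)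
6 | tert-butyl{[(4E,6E)-7-[(4S)-2,2-dimethyl-1,3-dioxolan-4-yl]-4-methylhepta-4,6-dien-1-yl]oxy}diphenylsilane | CC1(C)OC[C@@H](O1)/C=C/C=C(\C)CCCO[Si](c1ccccc1)(c1ccccc1)C(C)(C)C | intermediate
7 | methyl hydrogen malonate | COC(=O)CC(=O)O | starting material
8 | methyl 2-oxotetrahydrofuran-3-carboxylate with the (4S)-dioxolanyl group on ring C4 (= C7) and the (1E)-2-methyl-5-(TBDPS-oxy)pent-1-enyl group on ring C5 (= C6), all-trans; 6R,7S,8S | COC(=O)[C@@H]1C(=O)O[C@H](/C=C(\C)CCCO[Si](c3ccccc3)(c3ccccc3)C(C)(C)C)[C@H]1[C@H]2COC(C)(C)O2 | intermediate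
9 | as 8 with free C1 hydroxyl | COC(=O)[C@@H]1C(=O)O[C@H](/C=C(\C)CCCO)[C@H]1[C@H]2COC(C)(C)O2 | intermediate
10 | as 8 with C1 aldehyde | COC(=O)[C@@H]1C(=O)O[C@H](/C=C(\C)CCC=O)[C@H]1[C@H]2COC(C)(C)O2 | intermediate
11 | as 8 with terminal alkyne C1≡C10–H in place of C1–O | COC(=O)[C@@H]1C(=O)O[C@H](/C=C(\C)CCC#C)[C@H]1[C@H]2COC(C)(C)O2 | intermediate
12 | α-carboxy lactone (acid of 11) | OC(=O)[C@@H]1C(=O)O[C@H](/C=C(\C)CCC#C)[C@H]1[C@H]2COC(C)(C)O2 | intermediate
13 | Mannich base: C11 carries CO2H and CH2NEt2 (C11 mixture) | CCN(CC)CC1(C(=O)O)C(=O)O[C@H](/C=C(\C)CCC#C)[C@H]1[C@H]2COC(C)(C)O2 | intermediate (not isolated)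
14 | α-methylene γ-lactone (C11=C13), trans at C6/C7, with (E)-2-methylhept-1-en-6-ynyl arm on C6 and dioxolane on C7 | C=C1C(=O)O[C@H](/C=C(\C)CCC#C)[C@H]1[C@H]2COC(C)(C)O2 | intermediate
15 | as 14 with 1-iodoalkyne (C10–I) | C=C1C(=O)O[C@H](/C=C(\C)CCC#CI)[C@H]1[C@H]2COC(C)(C)O2 | intermediate
16 | as 15 with free C8 and C9 hydroxyls | C=C1C(=O)O[C@H](/C=C(\C)CCC#CI)[C@H]1[C@H](O)CO | intermediate
17 | as 16 with C9–OSiEt3 and free C8–OH | C=C1C(=O)O[C@H](/C=C(\C)CCC#CI)[C@H]1[C@H](O)CO[Si](CC)(CC)CC | intermediate
18 | methyl 2-(hydroxymethyl)acrylate | C=C(CO)C(=O)OC | starting material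
19 | methyl 2-[(tert-butyldimethylsilyloxy)methyl]acrylate | C=C(CO[Si](C)(C)C(C)(C)C)C(=O)OC | intermediate
20 | 2-[(tert-butyldimethylsilyloxy)methyl]acrylic acid | C=C(CO[Si](C)(C)C(C)(C)C)C(=O)O | intermediate
21 | mixed anhydride of 20 with 2,4,6-trichlorobenzoic acid | C=C(CO[Si](C)(C)C(C)(C)C)C(=O)OC(=O)c1c(Cl)cc(Cl)cc1Cl | intermediate (not isolated)
22 | as 17 with C8–O acylated by 2-[(TBS-oxy)methyl]acryloyl | C=C1C(=O)O[C@H](/C=C(\C)CCC#CI)[C@H]1[C@H](OC(=O)C(=C)CO[Si](C)(C)C(C)(C)C)CO[Si](CC)(CC)CC | intermediate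
23 | as 22 with C9 aldehyde | C=C1C(=O)O[C@H](/C=C(\C)CCC#CI)[C@H]1[C@H](OC(=O)C(=C)CO[Si](C)(C)C(C)(C)C)C=O | intermediate
24 | ten-membered ring with C1≡C10 alkyne, E-C4=C5, trans-fused 6,12-lactone, C8 ester, (9R)-hydroxyl (8,9-anti) | C=C(CO[Si](C)(C)C(C)(C)C)C(=O)O[C@H]1[C@H]2C(=C)C(=O)O[C@@H]2/C=C(\C)CCC#C[C@H]1O | intermediate
25 | C9 ketone of 24 (cyclic ynone) | C=C(CO[Si](C)(C)C(C)(C)C)C(=O)O[C@H]1[C@H]2C(=C)C(=O)O[C@@H]2/C=C(\C)CCC#CC1=O | intermediate
26 | C9 epimer of 24, (9S)-hydroxyl (8,9-syn) | C=C(CO[Si](C)(C)C(C)(C)C)C(=O)O[C@H]1[C@H]2C(=C)C(=O)O[C@@H]2/C=C(\C)CCC#C[C@@H]1O | intermediate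
27 | ring-cis C1=C10 alkene with Bu3Sn on C10 (trans to C2), C9 hydroxyl placed as in 26 | C=C(CO[Si](C)(C)C(C)(C)C)C(=O)O[C@H]1[C@H]2C(=C)C(=O)O[C@@H]2/C=C(\C)CC/C=C(/[Sn](CCCC)(CCCC)CCCC)[C@@H]1O | intermediate (not isolated)
28 | as 27 with iodine on C10 | C=C(CO[Si](C)(C)C(C)(C)C)C(=O)O[C@H]1[C@H]2C(=C)C(=O)O[C@@H]2/C=C(\C)CC/C=C(/I)[C@@H]1O | intermediate
29 | as 27 with CO2Me on C10 (1(10)E enoate), free (9S)-hydroxyl | C=C(CO[Si](C)(C)C(C)(C)C)C(=O)O[C@H]1[C@H]2C(=C)C(=O)O[C@@H]2/C=C(\C)CC/C=C(/C(=O)OC)[C@@H]1O | intermediate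
30 | C9 acetate of 29 (side-chain TBS ether of the target) | C=C(CO[Si](C)(C)C(C)(C)C)C(=O)O[C@H]1[C@H]2C(=C)C(=O)O[C@@H]2/C=C(\C)CC/C=C(/C(=O)OC)[C@@H]1OC(C)=O | intermediate
31 | CNP0291058.1, (6R,7S,8S,9S) melampolide: 9-acetoxy-8-[2-(hydroxymethyl)acryloyloxy]-14-methyl ester 6,12-lactone | C=C(CO)C(=O)O[C@H]1[C@H]2C(=C)C(=O)O[C@@H]2/C=C(\C)CC/C=C(/C(=O)OC)[C@@H]1OC(C)=O | target

Total step count: 23 (21 on the main line plus 2 for acid 20).
Longest linear sequence: 20 steps (steps 1, 3–12, 15–23).

Steps most likely to fail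

1. Step 4. The radical may add with poor face selectivity at C7 or partly at C4, the allyl cation may be intercepted by acetate or lose a proton, and the ketal may be cleaved in the acidic medium. The fallback sets out from diene 6 and returns at 8, replacing the radical step by a carbene addition. Rh2(OAc)4-catalysed cyclopropanation of 6 with dimethyl diazomalonate at the disubstituted C6=C7 bond would give the trans vinylcyclopropane diester F1, with C7 fixed in a stereospecific concerted addition. Mono-saponification (KOH, 1 equiv, MeOH) would give the half-acid F2. On warming in toluene F2 should ionise its allylic C6–C11 bond and close the carboxyl oxygen on C6, the known rearrangement of vinylcyclopropane-1,1-dicarboxylic acids to γ-vinyl lactones, giving 8.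

2. Step 17. The ten-membered ring holding both the alkyne and the E-alkene may close too slowly, so that reduction of the iodoalkyne or intermolecular coupling takes over. The fallback sets out from aldehyde 10 and returns at 30; it brings in the ester carbon before ring closure so that the ring closes at an sp2 carbon.
   - Wittig reaction of 10 with methyl 2-iodo-2-(triphenylphosphoranylidene)acetate would give the (Z)-α-iodo enoate F3.
   - Hydrolysis as in step 8 would give the acid F4, which with (CH2O)n/Et2NH would pass through the Mannich base F5 to the α-methylene lactone F6.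
   - Ketal hydrolysis would give the diol F7, silylation the C9 triethylsilyl ether F8, Yamaguchi acylation with 20 (through 21) the C8 ester F9, and Swern oxidation the aldehyde F10.
   - Nickel/chromium-mediated alkenyl iodide–aldehyde coupling (CrCl2, NiCl2 cat., DMSO, high dilution) would close the ring with retention of alkene geometry. With addition anti to the C8–O bond it would give the 9-epimeric allylic alcohol F11.
   - Mitsunobu inversion of F11 with acetic acid (PPh3, diisopropyl azodicarboxylate) would then give 30.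

3. Step 19. Hydride delivery may show poor face selectivity against the ring bias, or the strained ynone may undergo conjugate reduction or decompose. The fallback sets out from alcohol 24 and returns at 30, replacing the redox correction by an SN2 inversion. Mitsunobu reaction of 24 with acetic acid (PPh3, diisopropyl azodicarboxylate, toluene, 0 °C) would give the inverted (9S) propargylic acetate F12. Hydrostannation as in step 20 would give the alkenylstannane F13 and NIS the alkenyl iodide F14. Methoxycarbonylation as in step 21 would give 30, so steps 18, 19 and 22 would not be needed.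

Further compounds
F1 | step 4 | dimethyl trans-2-alkenyl-3-dioxolanylcyclopropane-1,1-dicarboxylate (C6, C7, C11 ring) | COC(=O)C1(C(=O)OC)[C@H](/C=C(\C)CCCO[Si](c2ccccc2)(c2ccccc2)C(C)(C)C)[C@H]1[C@H]3COC(C)(C)O3
F2 | step 4 | half-acid of F1 (C11 mixture) | OC(=O)C1(C(=O)OC)[C@H](/C=C(\C)CCCO[Si](c2ccccc2)(c2ccccc2)C(C)(C)C)[C@H]1[C@H]3COC(C)(C)O3
F3 | step 17 | (Z)-α-iodo enoate of 10 (I cis to C2) | COC(=O)[C@@H]1C(=O)O[C@H](/C=C(\C)CC/C=C(\I)C(=O)OC)[C@H]1[C@H]2COC(C)(C)O2
F4 | step 17 | α-carboxy lactone from F3 | OC(=O)[C@@H]1C(=O)O[C@H](/C=C(\C)CC/C=C(\I)C(=O)OC)[C@H]1[C@H]2COC(C)(C)O2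
F5 | step 17 | Mannich base from F4 (C11 mixture) | CCN(CC)CC1(C(=O)O)C(=O)O[C@H](/C=C(\C)CC/C=C(\I)C(=O)OC)[C@H]1[C@H]2COC(C)(C)O2
F6 | step 17 | α-methylene lactone with iodo enoate arm | C=C1C(=O)O[C@H](/C=C(\C)CC/C=C(\I)C(=O)OC)[C@H]1[C@H]2COC(C)(C)O2
F7 | step 17 | 8,9-diol from F6 | C=C1C(=O)O[C@H](/C=C(\C)CC/C=C(\I)C(=O)OC)[C@H]1[C@H](O)CO
F8 | step 17 | C9 triethylsilyl ether of F7 | C=C1C(=O)O[C@H](/C=C(\C)CC/C=C(\I)C(=O)OC)[C@H]1[C@H](O)CO[Si](CC)(CC)CC
F9 | step 17 | C8 ester of F8 with acid 20 | C=C1C(=O)O[C@H](/C=C(\C)CC/C=C(\I)C(=O)OC)[C@H]1[C@H](OC(=O)C(=C)CO[Si](C)(C)C(C)(C)C)CO[Si](CC)(CC)CC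
F10 | step 17 | C9 aldehyde from F9 | C=C1C(=O)O[C@H](/C=C(\C)CC/C=C(\I)C(=O)OC)[C@H]1[C@H](OC(=O)C(=C)CO[Si](C)(C)C(C)(C)C)C=O
F11 | step 17 | C9 epimer of 29 (9R, 8,9-anti) | C=C(CO[Si](C)(C)C(C)(C)C)C(=O)O[C@H]1[C@H]2C(=C)C(=O)O[C@@H]2/C=C(\C)CC/C=C(/C(=O)OC)[C@H]1O
F12 | step 19 | (9S) propargylic acetate of the cyclic alkyne | C=C(CO[Si](C)(C)C(C)(C)C)C(=O)O[C@H]1[C@H]2C(=C)C(=O)O[C@@H]2/C=C(\C)CCC#C[C@@H]1OC(C)=O
F13 | step 19 | C10 tributylstannyl alkene, C9 acetate | C=C(CO[Si](C)(C)C(C)(C)C)C(=O)O[C@H]1[C@H]2C(=C)C(=O)O[C@@H]2/C=C(\C)CC/C=C(/[Sn](CCCC)(CCCC)CCCC)[C@@H]1OC(C)=O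
F14 | step 19 | C10 iodo alkene, C9 acetate | C=C(CO[Si](C)(C)C(C)(C)C)C(=O)O[C@H]1[C@H]2C(=C)C(=O)O[C@@H]2/C=C(\C)CC/C=C(/I)[C@@H]1OC(C)=O
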